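Ring B is not brought in as an aryl building block but is grown on the chromone. Disconnecting the C1'–C2' and C5'–C6' bonds leaves a terminal alkyne on C2 of ring C and a symmetric 2,3-bis(silyloxy)butadiene. Their Diels–Alder union closes the ring B carbocycle in one operation and delivers both oxygens to the neighbouring carbons C3' and C4' as silyl enol ethers, so the catechol needs no ether protection that would compete with the ring A methyl ethers on O6, O7 and O8 in the final deprotection. The precursor is 3-benzyloxy-2-ethynyl-5,6,7,8-tetramethoxychromone; dehydrogenation and one BCl3 treatment complete the synthesis.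

Key step: step 9

Remark: the Weinreb amide 6 is taken as a catalogue compound (otherwise one amidation from benzyloxyacetyl chloride and MeNHOMe·HCl); the Z geometry drawn for the transient enaminones 9 and 10 has no bearing on ring closure.

Step 1
Reactants: 1 1,2,3,4-tetramethoxybenzene
Product: 4 2,3,4,5-tetramethoxyphenol, via aryllithium 2 (not isolated), via lithium arylborate 3 (not isolated)
Conditions: n-BuLi, TMEDA, THF, 0 °C → rt; B(OMe)3, −78 °C → rt; AcOH, 30% aq. H2O2 (1.2 equiv), 0 °C → rt; aq. Na2SO3
Reagents that add atoms: hydrogen peroxide, OO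
Why: Directed ortho-lithiation (the two ring C–H positions are equivalent, so only one aryllithium can form), borylation and peroxide oxidation with 1,2-aryl migration from boron to oxygen is the standard lithiation–borylation–oxidation route from an arene C–H to a phenol.

Step 2
Reactants: 4 2,3,4,5-tetramethoxyphenol
Product: 5 1,2,3,4-tetramethoxy-5-(methoxymethoxy)benzene
Conditions: MOMCl, i-Pr2NEt, CH2Cl2, 0 °C → rt
Reagents that add atoms: chloromethyl methyl ether, COCCl
Why: O-Alkylation of the phenol with an α-chloro ether (Williamson-type acetal formation) installs a MOM group that tolerates and directs the lithiation of step 3 and is lost under the acid of step 4.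

Step 3
Reactants: 5 1,2,3,4-tetramethoxy-5-(methoxymethoxy)benzene; 6 N-methoxy-N-methyl-2-(benzyloxy)acetamide
Product: 8 2-(benzyloxy)-1-[2-(methoxymethoxy)-3,4,5,6-tetramethoxyphenyl]ethan-1-one, via pentaalkoxyphenyllithium 7 (not isolated)
Conditions: n-BuLi, THF, 0 °C; 6, −78 → 0 °C; H2O
Reagents that add atoms: none
Why: Directed ortho-lithiation removes the only remaining ring proton, which lies between the OMOM and OMe groups, and the Weinreb ketone synthesis stops at the ketone because the chelated tetrahedral adduct survives until the quench, so neither the benzyl ether nor the methyl ethers ever meet a Lewis acid.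

Step 4
Reactants: 8 2-(benzyloxy)-1-[2-(methoxymethoxy)-3,4,5,6-tetramethoxyphenyl]ethan-1-one
Product: 11 3-(benzyloxy)-5,6,7,8-tetramethoxy-4H-chromen-4-one, via MOM-protected enaminone 9 (not isolated), via phenolic enaminone 10 (not isolated)
Conditions: Me2NCH(OMe)2, toluene, 100 °C; concentrate; HCl, MeOH, 50 °C
Reagents that add atoms: N,N-dimethylformamide dimethyl acetal, COC(OC)N(C)C
Why: Condensation of the α-alkoxy ketone methylene with the amide acetal gives a β-dimethylamino enone, and acid then removes the MOM acetal so that the freed phenol closes ring C by 6-endo-trig oxa-Michael addition and loss of dimethylamine (enaminone route to 3-substituted chromones).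

Step 5
Reactants: 11 3-(benzyloxy)-5,6,7,8-tetramethoxy-4H-chromen-4-one
Product: 13 3-(benzyloxy)-2-iodo-5,6,7,8-tetramethoxy-4H-chromen-4-one, via bis(chromon-2-yl)zinc 12 (not isolated)
Conditions: Zn(TMP)2·2MgCl2·2LiCl (0.6 equiv; TMP = 2,2,6,6-tetramethylpiperidide), THF, −30 °C → rt; I2, THF, 0 °C; aq. Na2S2O3
Reagents that add atoms: iodine, II
Why: Deprotonative zincation with a hindered zinc amide takes the only pyranone C–H, at C2, which is acidified by O1 and by MgCl2 coordination to the C4 carbonyl; the covalent C–Zn bond neither opens ring C nor attacks the carbonyl, and iodinolysis of that bond gives the iodide.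

Step 6
Reactants: 13 3-(benzyloxy)-2-iodo-5,6,7,8-tetramethoxy-4H-chromen-4-one; 14 trimethylsilylacetylene
Product: 15 3-(benzyloxy)-5,6,7,8-tetramethoxy-2-[(trimethylsilyl)ethynyl]-4H-chromen-4-one
Conditions: PdCl2(PPh3)2 (3 mol %), CuI (5 mol %), Et3N, THF, rt
Reagents that add atoms: none
Why: Sonogashira coupling should be fast because the 2-iodochromone is a β-iodo enone that undergoes ready oxidative addition, and a tertiary amine is used so that no amine can displace the iodide at C2 by addition–elimination.

Step 7
Reactants: 15 3-(benzyloxy)-5,6,7,8-tetramethoxy-2-[(trimethylsilyl)ethynyl]-4H-chromen-4-one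
Product: 16 3-(benzyloxy)-2-ethynyl-5,6,7,8-tetramethoxy-4H-chromen-4-one
Conditions: Bu4NF, AcOH, THF, 0 °C
Reagents that add atoms: none
Why: Fluoride-induced protodesilylation of the alkynylsilane is buffered with acetic acid so that no basic nucleophile is present to add to the conjugated alkyne or to C2 of the pyranone.

Step 8
Reactants: 17 2,3-butanedione
Product: 18 2,3-bis(trimethylsilyloxy)buta-1,3-diene
Conditions: Me3SiOTf (2.2 equiv), Et3N (2.5 equiv), Et2O, 0 °C → rt; distil
Reagents that add atoms: trimethylsilyl trifluoromethanesulfonate, C[Si](C)(C)OS(=O)(=O)C(F)(F)F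
Why: Double enolisation and O-silylation of the 1,2-diketone by a silyl triflate and a tertiary amine (soft enolisation) gives the bis(silyl enol ether), a known distillable diene.

Step 9
Reactants: 16 3-(benzyloxy)-2-ethynyl-5,6,7,8-tetramethoxy-4H-chromen-4-one; 18 2,3-bis(trimethylsilyloxy)buta-1,3-diene
Product: 19 3-(benzyloxy)-2-[4,5-bis(trimethylsilyloxy)cyclohexa-1,4-dien-1-yl]-5,6,7,8-tetramethoxy-4H-chromen-4-one
Conditions: 18 (4 equiv), 2,6-di-tert-butyl-4-methylphenol (cat.), toluene, 140 °C, sealed tube, argon; volatiles and excess 18 removed in vacuo, crude 19 carried on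
Reagents that add atoms: none
Why: A concerted, thermally allowed suprafacial [4+2] cycloaddition of normal electron demand joins the two CH2 termini of diene 18, whose HOMO is raised by the two silyloxy groups, to the two alkyne carbons of 16, whose LUMO is lowered by conjugation through C2=C3 to the C4 carbonyl. The closest known reaction type is the Diels–Alder addition of 2,3-bis(silyloxy)butadienes to acetylenic ketones and esters, whose cyclohexa-1,4-diene adducts are dehydrogenated to catechol derivatives. Ring B is closed as a six-membered carbocycle by intermolecular [4+2] annulation, the C1'–C2' and C5'–C6' bonds being formed in the same event, so no separate cyclisation mode has to be chosen. No stereocentre arises, because the adduct contains only sp2 carbons and two CH2 groups. The step needs chemoselectivity for the terminal alkyne over the C2=C3 alkene of ring C, which is secured by the tetrasubstitution of that alkene and by the donor oxygens O1 and O3 on it, while regiochemistry does not arise because the diene is C2-symmetric. A second addition is not expected, since the alkenes left in the adduct are either electron-rich or unactivated.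

Step 10
Reactants: 19 3-(benzyloxy)-2-[4,5-bis(trimethylsilyloxy)cyclohexa-1,4-dien-1-yl]-5,6,7,8-tetramethoxy-4H-chromen-4-one
Product: 21 3-(benzyloxy)-2-(3,4-dihydroxyphenyl)-5,6,7,8-tetramethoxy-4H-chromen-4-one, via bis(trimethylsilyl) ether 20 (not isolated)
Conditions: DDQ (1.0 equiv), toluene, 0 °C → rt; filter off the hydroquinone; citric acid, MeOH, rt
Reagents that add atoms: none
Why: DDQ abstracts hydride from a doubly allylic CH2 of the cyclohexa-1,4-diene to give an oxygen-stabilised cyclohexadienyl cation that loses a proton, aromatisation being the driving force (quinone dehydrogenation), and the resulting aryl trimethylsilyl ethers are methanolysed under weak acid while the benzyl and methyl ethers are untouched.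

Step 11
Reactants: 21 3-(benzyloxy)-2-(3,4-dihydroxyphenyl)-5,6,7,8-tetramethoxy-4H-chromen-4-one
Product: 22 3,5,3',4'-tetrahydroxy-6,7,8-trimethoxyflavone
Conditions: BCl3 (6 equiv), pentamethylbenzene (5 equiv), CH2Cl2, −78 → 0 °C; 1 M aq. HCl
Reagents that add atoms: none
Why: Lewis-acid ether cleavage by BCl3 removes the benzyl group, whose cation is trapped by pentamethylbenzene so that the electron-rich rings are not C-benzylated, and cleaves only the C5 methyl ether, because only O5 can form a six-membered boron chelate with the C4 carbonyl, which the ethers at C6, C7 and C8 lack.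

Compound list
1 | 1,2,3,4-tetramethoxybenzene | COc1ccc(OC)c(OC)c1OC | starting material
2 | (2,3,4,5-tetramethoxyphenyl)lithium | [Li]c1cc(OC)c(OC)c(OC)c1OC | intermediate
3 | lithium trimethoxy(2,3,4,5-tetramethoxyphenyl)borate | [Li+].CO[B-](OC)(OC)c1cc(OC)c(OC)c(OC)c1OC | intermediate
4 | 2,3,4,5-tetramethoxyphenol | Oc1cc(OC)c(OC)c(OC)c1OC | intermediate
5 | 1,2,3,4-tetramethoxy-5-(methoxymethoxy)benzene | COCOc1cc(OC)c(OC)c(OC)c1OC | intermediate
6 | N-methoxy-N-methyl-2-(benzyloxy)acetamide | CON(C)C(=O)COCc1ccccc1 | starting material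
7 | [2-(methoxymethoxy)-3,4,5,6-tetramethoxyphenyl]lithium | [Li]c1c(OC)c(OC)c(OC)c(OC)c1OCOC | intermediate
8 | 2-(benzyloxy)-1-[2-(methoxymethoxy)-3,4,5,6-tetramethoxyphenyl]ethan-1-one | COCOc1c(OC)c(OC)c(OC)c(OC)c1C(=O)COCc1ccccc1 | intermediate
9 | (Z)-2-(benzyloxy)-3-(dimethylamino)-1-[2-(methoxymethoxy)-3,4,5,6-tetramethoxyphenyl]prop-2-en-1-one | CN(C)/C=C(\OCc1ccccc1)C(=O)c1c(OC)c(OC)c(OC)c(OC)c1OCOC | intermediate
10 | (Z)-2-(benzyloxy)-3-(dimethylamino)-1-(2-hydroxy-3,4,5,6-tetramethoxyphenyl)prop-2-en-1-one | CN(C)/C=C(\OCc1ccccc1)C(=O)c1c(OC)c(OC)c(OC)c(OC)c1O | intermediate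
11 | 3-(benzyloxy)-5,6,7,8-tetramethoxy-4H-chromen-4-one | c1oc2c(OC)c(OC)c(OC)c(OC)c2c(=O)c1OCc1ccccc1 | intermediate
12 | bis[3-(benzyloxy)-5,6,7,8-tetramethoxy-4-oxo-4H-chromen-2-yl]zinc | [Zn](c1oc2c(OC)c(OC)c(OC)c(OC)c2c(=O)c1OCc1ccccc1)c1oc2c(OC)c(OC)c(OC)c(OC)c2c(=O)c1OCc1ccccc1 | intermediate
13 | 3-(benzyloxy)-2-iodo-5,6,7,8-tetramethoxy-4H-chromen-4-one | Ic1oc2c(OC)c(OC)c(OC)c(OC)c2c(=O)c1OCc1ccccc1 | intermediate
14 | trimethylsilylacetylene | C#C[Si](C)(C)C | starting material
15 | 3-(benzyloxy)-5,6,7,8-tetramethoxy-2-[(trimethylsilyl)ethynyl]-4H-chromen-4-one | C[Si](C)(C)C#Cc1oc2c(OC)c(OC)c(OC)c(OC)c2c(=O)c1OCc1ccccc1 | intermediate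
16 | 3-(benzyloxy)-2-ethynyl-5,6,7,8-tetramethoxy-4H-chromen-4-one | C#Cc1oc2c(OC)c(OC)c(OC)c(OC)c2c(=O)c1OCc1ccccc1 | intermediate
17 | 2,3-butanedione | CC(=O)C(C)=O | starting material
18 | 2,3-bis(trimethylsilyloxy)buta-1,3-diene | C=C(O[Si](C)(C)C)C(=C)O[Si](C)(C)C | intermediate
19 | 3-(benzyloxy)-2-[4,5-bis(trimethylsilyloxy)cyclohexa-1,4-dien-1-yl]-5,6,7,8-tetramethoxy-4H-chromen-4-one | C[Si](C)(C)OC1=C(O[Si](C)(C)C)CC(c2oc3c(OC)c(OC)c(OC)c(OC)c3c(=O)c2OCc2ccccc2)=CC1 | intermediate
20 | 3-(benzyloxy)-2-[3,4-bis(trimethylsilyloxy)phenyl]-5,6,7,8-tetramethoxy-4H-chromen-4-one | COc1c(OC)c(OC)c2c(=O)c(OCc3ccccc3)c(-c3ccc(O[Si](C)(C)C)c(O[Si](C)(C)C)c3)oc2c1OC | intermediate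
21 | 3-(benzyloxy)-2-(3,4-dihydroxyphenyl)-5,6,7,8-tetramethoxy-4H-chromen-4-one | COc1c(OC)c(OC)c2c(=O)c(OCc3ccccc3)c(-c3ccc(O)c(O)c3)oc2c1OC | intermediate
22 | 3,5,3',4'-tetrahydroxy-6,7,8-trimethoxyflavone, i.e. 2-(3,4-dihydroxyphenyl)-3,5-dihydroxy-6,7,8-trimethoxy-4H-chromen-4-one | COc1c(OC)c(O)c2c(=O)c(O)c(-c3ccc(O)c(O)c3)oc2c1OC | target

Total step count: 11. Longest linear sequence: 10 steps (steps 1–7 and 9–11); the diene is a one-step branch (step 8).

Steps most likely to fail

1. Step 9. The cycloaddition may be too slow at temperatures the reagents tolerate, so that oligomerisation of the diene, polymerisation of the terminal alkyne or acid-induced loss of the silyl groups outruns ring formation. The fallback gives up the de novo construction of ring B and attaches it as a preformed arene. It sets out from chromone 11: the zinc reagent 12 generated as in step 5 is not iodinated but submitted to Negishi cross-coupling with commercial 4-bromo-1,2-bis(benzyloxy)benzene (Pd(OAc)2, SPhos, THF, 50 °C). This should give 3-(benzyloxy)-2-[3,4-bis(benzyloxy)phenyl]-5,6,7,8-tetramethoxy-4H-chromen-4-one F1. The BCl3/pentamethylbenzene treatment of step 11 would then remove the three benzyl groups and the C5 methyl group together and return to the route at target 22.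

2. Step 5. Deprotonation of the electron-rich pyranone may stay incomplete, or the metalated ring C may open. The fallback replaces C–H metalation by nucleophilic alkynylation of the silyl-activated chromone. It sets out from 11, which on treatment with t-BuMe2SiOTf, CuI (cat.), i-Pr2NEt and alkyne 14 in CH2Cl2 should take up the copper acetylide at C2. The product would be racemic 3-(benzyloxy)-4-(tert-butyldimethylsilyloxy)-5,6,7,8-tetramethoxy-2-[(trimethylsilyl)ethynyl]-2H-chromene F2. DDQ would then abstract the C2 hydride and, with loss of the silyl group from O4, restore the chromone, returning to the route at alkyne 15.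

3. Step 11. The C6 methyl ether next to the boron-bound O5 may be cleaved as well, cleavage at C5 may stop short, or the catechol may oxidise during work-up. The fallback separates the two cleavages and changes both mechanisms. It sets out from 21, whose benzyl group is removed by hydrogenolysis (H2, Pd/C, EtOAc/MeOH) to give 2-(3,4-dihydroxyphenyl)-3-hydroxy-5,6,7,8-tetramethoxy-4H-chromen-4-one F3. AlCl3 in MeCN (rt to 50 °C, then aq. HCl) would then cleave only the peri C5 methyl ether through the aluminium chelate with the C4 carbonyl, returning to the route at target 22.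

Further compounds
F1 | step 9 | 3-(benzyloxy)-2-[3,4-bis(benzyloxy)phenyl]-5,6,7,8-tetramethoxy-4H-chromen-4-one | COc1c(OC)c(OC)c2c(=O)c(OCc3ccccc3)c(-c3ccc(OCc4ccccc4)c(OCc4ccccc4)c3)oc2c1OC
F2 | step 5 | racemic 3-(benzyloxy)-4-(tert-butyldimethylsilyloxy)-5,6,7,8-tetramethoxy-2-[(trimethylsilyl)ethynyl]-2H-chromene | C[Si](C)(C)C#CC1Oc2c(OC)c(OC)c(OC)c(OC)c2C(O[Si](C)(C)C(C)(C)C)=C1OCc1ccccc1
F3 | step 11 | 2-(3,4-dihydroxyphenyl)-3-hydroxy-5,6,7,8-tetramethoxy-4H-chromen-4-one | COc1c(OC)c(OC)c2c(=O)c(O)c(-c3ccc(O)c(O)c3)oc2c1OC
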